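**Retrosynthetic overview**

1. Target 20 is (13R)-8α,15-epoxylabdan-16-yl acetate: a trans-decalin (rings A and B) fused at C8/C9 to an oxocane (O–C15–C14–C13–C12–C11–C9–C8) with C16 on C13. The strategy rests on this ring: a bond between C12 and C15 would shrink it to a six-membered dihydropyranone (O, C15, C12, C11, C9, C8) and leave C13–C14 as a two-carbon bridge, i.e. a fused cyclobutane.
2. Endgame disconnections: acetate and C11 methylene from the 16-hydroxy 11-ketone 17; C13–H from ligand-controlled CuH reduction of the 12-en-11-one 16; 16 from the 13(16)-methylene ketone 14 by epoxidation and E1cB opening; 14 from cyclobutane 11 by cleavage of C12–C15 with hydride capture.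
3. Key disconnection: 11 to dihydropyranone 9 plus allene ([2+2] photocycloaddition, new bonds C12–C13 and C14–C15).
4. 9 from (+)-sclareolide: α-hydroxylation, reduction and glycol cleavage to 8α-hydroxydriman-11-al, ethynyl addition, oxidation, 6-endo cyclisation.
5. Ring order: A and B come with sclareolide; ring C (pyranone) in step 6; cyclobutane in step 7; oxocane by two-carbon ring expansion in step 8.

Key step: step 7

Assumptions: (a) Labdane numbering is used for all compounds (decalin C1–C10; C17 is the methyl on C8; the ring oxygen joins C8 and C15; C16 sits on C13). (b) C11 of 3, 4 and 7 and C13 of 15 are formed as epimer mixtures and carried on as such, because each of these centres is later cleaved or becomes sp2. (c) In step 11 the (S)-ligand is written; the sense of induction on this ring system is assigned by analogy only, so the antipodal ligand is to be used, with no other change, if a pilot run shows the opposite sense.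

**Route**

Step 1
Reactants: 1 (+)-sclareolide
Product: 3 11-hydroxysclareolide (C11 epimers), via potassium lactone enolate 2 (not isolated)
Conditions: KN(SiMe3)2, THF, −78 °C; 2-(phenylsulfonyl)-3-phenyloxaziridine, −78 °C; AcOH
Reagents that add atoms: 2-(phenylsulfonyl)-3-phenyloxaziridine, O=S(=O)(N1OC1c1ccccc1)c1ccccc1
Why: The lactone is deprotonated only at C11 and the enolate is oxidised by the N-sulfonyloxaziridine (enolate α-hydroxylation); the C11 configuration is irrelevant because C12 is cleaved off in step 3 and C11 becomes a carbonyl carbon.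

Step 2
Reactants: 3 11-hydroxysclareolide
Product: 4 13,14,15,16-tetranorlabdane-8α,11,12-triol (C11 epimers)
Conditions: LiAlH4, THF, 0 °C → rt; H2O work-up
Reagents that add atoms: none
Why: LiAlH4 reduces the lactone to the primary alcohol and frees the tertiary C8 hydroxyl (ester reduction) without touching any stereocentre of the decalin.

Step 3
Reactants: 4 13,14,15,16-tetranorlabdane-8α,11,12-triol
Product: 5 8α-hydroxydriman-11-al
Conditions: NaIO4, THF/H2O, 0 °C → rt
Reagents that add atoms: none
Why: Periodate cleaves only the vicinal 11,12-diol (Malaprade glycol cleavage), the tertiary C8 hydroxyl being 1,3 to C11; the neutral medium keeps the β-hydroxy aldehyde from retro-aldol cleavage or dehydration, and C9 stays in its equatorial configuration.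

Step 4
Reactants: 5 8α-hydroxydriman-11-al; 6 ethynylmagnesium bromide
Product: 7 11-ethynyldrimane-8α,11-diol (C11 epimers)
Conditions: HC≡CMgBr (3 equiv), THF, −78 → 0 °C; aq NH4Cl
Reagents that add atoms: ethynylmagnesium bromide, C#C[Mg]Br
Why: One equivalent of the Grignard reagent deprotonates the C8 hydroxyl and a second adds to the aldehyde (Grignard 1,2-addition), the low temperature keeping addition ahead of retro-aldol opening of the magnesium aldolate; the new C11 centre is oxidised in the next step.

Step 5
Reactants: 7 11-ethynyldrimane-8α,11-diol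
Product: 8 11-ethynyl-8α-hydroxydriman-11-one
Conditions: Dess–Martin periodinane, pyridine, CH2Cl2, 0 °C → rt
Reagents that add atoms: none
Why: The hypervalent iodine reagent oxidises the secondary propargylic alcohol to the ynone (Dess–Martin oxidation) while the tertiary C8 hydroxyl cannot be oxidised, and the buffered medium avoids dehydration of the β-hydroxy ketone.

Step 6
Reactants: 8 11-ethynyl-8α-hydroxydriman-11-one
Product: 9 tricyclic dihydropyranone (ring C: O–C15H=C12H–C11(=O)–C9–C8; 8α-O and 9β-C11 trans-fused to ring B)
Conditions: Ph3PAuCl (5 mol %), AgOTf (5 mol %), CH2Cl2, rt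
Reagents that add atoms: none
Why: The cationic Ph3PAu π-acid activates the ynone for 6-endo-dig attack of the C8 hydroxyl on the β-carbon C15 (intramolecular hydroalkoxylation of a β-hydroxy ynone) and protodeauration releases the vinylogous ester; no stereocentre is formed and the trans ring fusion at C8/C9 is retained.

Step 7
Reactants: 9 tricyclic dihydropyranone; 10 allene
Product: 11 13-methylene cyclobutane photoadduct (cyclobutane C12–C13–C14–C15 cis-fused on the α face of ring C; H-12 and H-15 β; C16 methylene on C13)
Conditions: allene (10 equiv), THF, hν (medium-pressure Hg lamp, Pyrex, λ > 300 nm), −78 °C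
Reagents that add atoms: allene, C=C=C
Why: Excitation of the vinylogous-ester chromophore and intersystem crossing give the triplet enone, whose α-carbon C12 bonds to the central allene carbon to form an allyl/α-alkoxyalkyl 1,4-biradical that closes the C14–C15 bond after spin inversion. The closest known reaction type is the enone–allene [2+2] photocycloaddition used ahead of retro-aldol (de Mayo-type) fragmentations, which is also known for β-heteroatom-substituted enones. The cyclobutane (C12, C13, C14, C15) is closed by radical–radical combination of the 1,4-biradical and has to be cis-fused because C12 and C15 both lie in the six-membered ring C. The new stereocentres C12 and C15 are set by approach of allene to the α face, because the axial methyl groups on C8 and C10 cover the β face of the nearly flat ring C. The selectivity that matters is the head-to-head orientation (C13 on C12), which the stability of the allyl and α-oxy radical pair should secure; the facial outcome only decides whether one adduct or two are carried on, since C12 and C15 become methylene groups in step 8. Irradiation is to be stopped before full conversion so that the β,γ-unsaturated ketone product does not undergo a photochemical 1,3-acyl shift.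

Step 8
Reactants: 11 13-methylene cyclobutane photoadduct
Product: 14 8α,15-epoxylabd-13(16)-en-11-one, via oxocarbenium boron dienolate zwitterion 12 (not isolated), via triethylsilyl dienol ether 13 (not isolated)
Conditions: Et3SiH (3 equiv), BF3·OEt2 (0.3 equiv), CH2Cl2, −78 → −20 °C; aq NaHCO3; then oxalic acid, THF/H2O, 0 °C
Reagents that add atoms: none
Why: Proposed new method: BF3 on the C11 carbonyl oxygen pulls and the ring-oxygen lone pair pushes, so the strained C12–C15 bond, which is shared by both rings and aligned with the carbonyl π system as in de Mayo ring expansions, should heterolyse to a C15 oxocarbenium ion and a boron dienolate; Et3SiH reduces the oxocarbenium ion to the C15 methylene, the silyl cation caps the dienolate oxygen and returns BF3, and kinetic protonation at C12 on mild hydrolysis gives the β,γ-unsaturated ketone with no stereocentre of the decalin involved. The closest known reaction types are the Lewis-acid opening of alkoxy-substituted donor–acceptor cyclobutanes to 1,4-zwitterions and the silane reduction of cyclic oxocarbenium ions, whose combination into a reductive two-carbon ring expansion has not been shown on this substrate class.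

Step 9
Reactants: 14 8α,15-epoxylabd-13(16)-en-11-one
Product: 15 8α,15:13,16-diepoxylabdan-11-one (C13 epimers)
Conditions: dimethyldioxirane (acetone solution), CH2Cl2, 0 °C
Reagents that add atoms: dimethyldioxirane, CC1(C)OO1
Why: The neutral dioxirane epoxidises the electron-rich 1,1-disubstituted C13=C16 double bond (alkene epoxidation) and leaves the ketone and the ether alone; the spiro centre C13 becomes sp2 in the next step.

Step 10
Reactants: 15 8α,15:13,16-diepoxylabdan-11-one
Product: 16 8α,15-epoxy-16-hydroxylabd-12-en-11-one (ring-cis C12=C13)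
Conditions: DBU (0.2 equiv), CH2Cl2, 0 °C
Reagents that add atoms: none
Why: DBU removes a C12 proton, which is α to the ketone and next to the epoxide carbon, and the enolate expels the epoxide oxygen from C13 (E1cB opening of a β,γ-epoxy ketone to a γ-hydroxy enone); the hindered tertiary C9–H is not touched under these mild conditions and the eight-membered ring enforces the cis double bond.

Step 11
Reactants: 16 8α,15-epoxy-16-hydroxylabd-12-en-11-one
Product: 17 (13S)-8α,15-epoxy-16-hydroxylabdan-11-one (same spatial arrangement at C13 as 13R in the target; the descriptor changes only through the C11 carbonyl)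
Conditions: Cu(OAc)2·H2O (5 mol %), (S)-DTBM-SEGPHOS (5 mol %), (EtO)2MeSiH, t-BuOH, toluene, 0 °C → rt; aq NH4F
Reagents that add atoms: none
Why: Ligated CuH delivers hydride to the β-carbon C13 of the enone and t-BuOH protonates the copper enolate (asymmetric conjugate reduction by 1,4-hydrosilylation), so the chiral bisphosphine selects the enone face and sets C13; the free primary hydroxyl is tolerated because any silyl ether formed on it is cleaved in the fluoride work-up.

Step 12
Reactants: 17 (13S)-8α,15-epoxy-16-hydroxylabdan-11-one
Product: 19 (13R)-8α,15-epoxylabdan-16-ol, via C11 hydrazone 18 (not isolated)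
Conditions: N2H4·H2O, diethylene glycol, 130 °C; then KOH, 200 °C
Reagents that add atoms: none
Why: Hydrazone formation at C11 and base-induced loss of N2 replace the carbonyl by CH2 (Wolff–Kishner reduction, Huang-Minlon conditions); the ether and the primary alcohol are inert to hot KOH, C13 is not α to the carbonyl and cannot epimerise, and C9 keeps its equatorial, thermodynamically preferred configuration.

Step 13
Reactants: 19 (13R)-8α,15-epoxylabdan-16-ol
Product: 20 (13R)-8α,15-epoxylabdan-16-yl acetate (target)
Conditions: Ac2O, pyridine, DMAP (cat.), CH2Cl2, rt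
Reagents that add atoms: acetic anhydride, CC(=O)OC(C)=O
Why: The only hydroxyl in the molecule, a primary one, is acylated under nucleophilic catalysis (DMAP-catalysed acetylation) without affecting any stereocentre.

**Compound list**

1 | (+)-sclareolide | O=C1O[C@]2(C)CC[C@H]3C(C)(C)CCC[C@]3(C)[C@H]2C1 | starting material
2 | potassium enolate of sclareolide (C11=C12) | [K+].[O-]C=1O[C@]2(C)CC[C@H]3C(C)(C)CCC[C@]3(C)[C@H]2C=1 | intermediate
3 | 11-hydroxysclareolide (C11 epimers) | O=C1O[C@]2(C)CC[C@H]3C(C)(C)CCC[C@]3(C)[C@H]2C1O | intermediate
4 | 13,14,15,16-tetranorlabdane-8α,11,12-triol (C11 epimers) | O[C@]1(C)CC[C@H]2C(C)(C)CCC[C@]2(C)[C@H]1C(O)CO | intermediate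
5 | 8α-hydroxydriman-11-al | O[C@]1(C)CC[C@H]2C(C)(C)CCC[C@]2(C)[C@H]1C=O | intermediate
6 | ethynylmagnesium bromide | C#C[Mg]Br | starting material
7 | 11-ethynyldrimane-8α,11-diol (C11 epimers) | O[C@]1(C)CC[C@H]2C(C)(C)CCC[C@]2(C)[C@H]1C(O)C#C | intermediate
8 | 11-ethynyl-8α-hydroxydriman-11-one | O[C@]1(C)CC[C@H]2C(C)(C)CCC[C@]2(C)[C@H]1C(=O)C#C | intermediate
9 | tricyclic dihydropyranone (O on C8, carbonyl C11 on C9, C12=C15) | O=C1C=CO[C@]2(C)CC[C@H]3C(C)(C)CCC[C@]3(C)[C@H]21 | intermediate
10 | allene | C=C=C | starting material
11 | 13-methylene cyclobutane photoadduct (α-face cyclobutane, H-12 and H-15 β) | C=C1C[C@@H]2O[C@]3(C)CC[C@H]4C(C)(C)CCC[C@]4(C)[C@H]3C(=O)[C@H]12 | intermediate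
12 | C15 oxocarbenium / C11 trifluoroborate dienolate zwitterion | C=C1CC=[O+][C@]2(C)CC[C@H]3C(C)(C)CCC[C@]3(C)[C@H]2C(O[B-](F)(F)F)=C1 | intermediate
13 | 11-triethylsilyloxy-8α,15-epoxylabda-11,13(16)-diene | C=C1CCO[C@]2(C)CC[C@H]3C(C)(C)CCC[C@]3(C)[C@H]2C(O[Si](CC)(CC)CC)=C1 | intermediate
14 | 8α,15-epoxylabd-13(16)-en-11-one | C=C1CCO[C@]2(C)CC[C@H]3C(C)(C)CCC[C@]3(C)[C@H]2C(=O)C1 | intermediate
15 | 8α,15:13,16-diepoxylabdan-11-one (C13 epimers) | O=C1CC2(CO2)CCO[C@]3(C)CC[C@H]4C(C)(C)CCC[C@]4(C)[C@H]31 | intermediate
16 | 8α,15-epoxy-16-hydroxylabd-12-en-11-one (ring-cis alkene) | O=C1/C=C(CO)\CCO[C@]2(C)CC[C@H]3C(C)(C)CCC[C@]3(C)[C@H]21 | intermediate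
17 | (13S)-8α,15-epoxy-16-hydroxylabdan-11-one | OC[C@H]1CCO[C@]2(C)CC[C@H]3C(C)(C)CCC[C@]3(C)[C@H]2C(=O)C1 | intermediate
18 | C11 hydrazone of 17 | OC[C@H]1CCO[C@]2(C)CC[C@H]3C(C)(C)CCC[C@]3(C)[C@H]2C(=NN)C1 | intermediate
19 | (13R)-8α,15-epoxylabdan-16-ol | OC[C@H]1CCO[C@]2(C)CC[C@H]3C(C)(C)CCC[C@]3(C)[C@H]2CC1 | intermediate
20 | (13R)-8α,15-epoxylabdan-16-yl acetate | CC(=O)OC[C@H]1CCO[C@]2(C)CC[C@H]3C(C)(C)CCC[C@]3(C)[C@H]2CC1 | target

**Step count**

Total step count: 13. Longest linear sequence: 13 steps, from (+)-sclareolide.

**Steps most likely to fail**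

Step 8 (reductive ring expansion, the step that carries the new-method label). The C15 oxocarbenium ion carries a tertiary alkyl group (C8) on oxygen and may fragment by C8–O ionisation before the silane reduces it. The dienol derivative may also be protonated at C16, so that the double bond moves into conjugation and the C16 handle is lost. The fallback sets out from 11 and comes back at 14, and it breaks the C12–C15 bond by single-electron reduction instead of Lewis-acid heterolysis. SmI2 in THF with HMPA and t-BuOH at −78 °C reduces the C11 ketone to its ketyl. The cyclobutylcarbinyl radical should open towards C15, because that gives an α-alkoxyalkyl radical, whereas C12–C13 cleavage would give a vinyl radical. A second electron and a proton turn C15 into CH2, and the samarium enolate is protonated at C12 to give 14 directly. This is the known reductive fragmentation of cyclobutyl ketones from enone photoadducts. New compound on the way: none F0.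

Step 7 (photocycloaddition). Allene may add in the reverse orientation, with its central carbon on C15, or the β,γ-unsaturated ketone adduct may absorb and rearrange by 1,3-acyl shift before the enone is consumed. The fallback sets out from 9 and comes back at 17: the two-carbon unit is added as ethylene, which has no regiochemistry, and C16 is introduced afterwards.
- Irradiation of 9 under ethylene (CH2Cl2, −78 °C, Pyrex) should give the ethylene photoadduct F1.
- SmI2 as above opens it to 8α,15-epoxy-16-norlabdan-11-one F2.
- IBX in DMSO at 70 °C dehydrogenates F2 on the only side that has a β-hydrogen (C12–C13, since C9 is flanked by the quaternary C8 and C10) to the ring-cis enone 8α,15-epoxy-16-norlabd-12-en-11-one F3.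
- Copper-catalysed conjugate addition of (i-PrO)Me2SiCH2MgCl (CuBr·SMe2, chiral ferrocenyl diphosphine, THF, −78 °C) gives (13S)-8α,15-epoxy-16-[isopropoxy(dimethyl)silyl]labdan-11-one F4, with C13 set by the ligand.
- Tamao oxidation (H2O2, KF, KHCO3, THF/MeOH) then gives 17.

Step 11 (asymmetric conjugate reduction). The conformation of the eight-membered enone, and not the ligand, may decide the face of hydride delivery to C13, so that the wrong epimer forms with either ligand antipode; 1,2-reduction may also compete. The fallback sets out from 16 and comes back at 20: C13 is set by a hydroxyl-directed hydrogenation, relayed from a C11 carbinol that is removed afterwards.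
- Acetylation of 16 (Ac2O, pyridine) gives 16-acetoxy-8α,15-epoxylabd-12-en-11-one F5.
- Luche reduction (NaBH4, CeCl3·7H2O, MeOH, −78 °C) gives 16-acetoxy-8α,15-epoxylabd-12-en-11-ol F6. The C11 epimer with the hydroxyl on the ring face that H-13 has to occupy is used; the other epimer is returned to F5 with Dess–Martin periodinane.
- Hydrogenation with [Ir(cod)(PCy3)(py)]PF6 (H2, CH2Cl2) should deliver hydrogen to C12=C13 from the hydroxyl-bearing face and give 16-acetoxy-8α,15-epoxylabdan-11-ol F7, with C13 as in the target.
- 1,1'-Thiocarbonyldiimidazole and DMAP (1,2-dichloroethane, 80 °C) give the 11-O-imidazolylthiocarbonyl derivative F8.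
- Barton–McCombie reduction (Bu3SnH, AIBN, toluene, 110 °C) gives 20 directly, so this sequence also replaces the Wolff–Kishner step.

Further compounds
F0 | step 8 | none | none
F1 | step 7 | ethylene photoadduct of 9 (cyclobutane on the α face, H-12 and H-15 β) | C1C[C@@H]2O[C@]3(C)CC[C@H]4C(C)(C)CCC[C@]4(C)[C@H]3C(=O)[C@H]12
F2 | step 7 | 8α,15-epoxy-16-norlabdan-11-one | O=C1CCCCO[C@]2(C)CC[C@H]3C(C)(C)CCC[C@]3(C)[C@H]21
F3 | step 7 | 8α,15-epoxy-16-norlabd-12-en-11-one (ring-cis alkene) | O=C1/C=C\CCO[C@]2(C)CC[C@H]3C(C)(C)CCC[C@]3(C)[C@H]21
F4 | step 7 | (13S)-8α,15-epoxy-16-[isopropoxy(dimethyl)silyl]labdan-11-one | CC(C)O[Si](C)(C)C[C@H]1CCO[C@]2(C)CC[C@H]3C(C)(C)CCC[C@]3(C)[C@H]2C(=O)C1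
F5 | step 11 | 16-acetoxy-8α,15-epoxylabd-12-en-11-one | O=C1/C=C(COC(C)=O)\CCO[C@]2(C)CC[C@H]3C(C)(C)CCC[C@]3(C)[C@H]21
F6 | step 11 | 16-acetoxy-8α,15-epoxylabd-12-en-11-ol (11-OH on the face of the future H-13) | O[C@@H]1/C=C(COC(C)=O)\CCO[C@]2(C)CC[C@H]3C(C)(C)CCC[C@]3(C)[C@H]21
F7 | step 11 | 16-acetoxy-8α,15-epoxylabdan-11-ol (11-OH cis to H-13, C13 as in 20) | CC(=O)OC[C@H]1CCO[C@]2(C)CC[C@H]3C(C)(C)CCC[C@]3(C)[C@H]2[C@H](O)C1
F8 | step 11 | O-(16-acetoxy-8α,15-epoxylabdan-11-yl) 1H-imidazole-1-carbothioate | CC(=O)OC[C@H]1CCO[C@]2(C)CC[C@H]3C(C)(C)CCC[C@]3(C)[C@H]2[C@H](OC(=S)n4ccnc4)C1
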